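**Plan**

Ring numbering used throughout: C1 = C(OH)(CH2OBz), with the CH2 as C7; C2 = CHCl; C3=C4; C5 = CHOH; C6 = CHOBz.
Retrosynthesis cuts, in this order: C2–Cl (back to a C2–OH of opposite configuration), the two benzoates, C1–O/C7–O (back to C1=CH2 and a C1 ketone), C3=C4 (back to a C4 selenide), then C2–C3 and C5–C6 together.
Feature used: C2–C1–C6, a carbinol carbon flanked by two heteroatom-bearing CH groups, is the α–C(=O)–α′ triad of dihydroxyacetone, and C3=C4–C5(OH) is an acrolein unit. The cyclohexene is therefore the α,α′-annulation product of a 1,3-dioxan-5-one and an acrolein, with the 1,3-dioxane (benzylidene acetal on O-2/O-6) as a temporary ring in a 2,4-dioxabicyclo[3.3.1]nonane.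
Forward: an enamine Michael/aldol annulation closes the carbocycle; selenoxide elimination unveils C3=C4; C1 is elaborated (Wittig, OsO4, BzCl); the acetal is removed; Cl enters at C2 by SN2; O-6 is benzoylated; the silyl ether is removed.
Stereochemistry: absolute sense and C2/C6 from the twofold-symmetric chiral amine of the enamine (stored in the acetal carbon), C5 from the aldol transition state, C1 from the face bias of the bicycle, C2–Cl from inversion.

Key step: step 2

Remark: 2-phenyl-1,3-dioxan-5-one (4) is taken as purchasable; it is otherwise one oxidation from commercial 1,3-O-benzylideneglycerol.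

**Step 1**
Reactants: 1 acrolein (prop-2-enal)
Product: 3 2-(phenylselanyl)prop-2-enal, via chloro selenide 2 (not isolated)
Conditions: PhSeCl, CH2Cl2, −78 °C → 0 °C; then Et3N, 0 °C
Reagents that add atoms: benzeneselenenyl chloride, Cl[Se]c1ccccc1
Why: α-Selenenylation of an enal by addition–elimination: PhSeCl adds across the C=C bond with selenium at the α-carbon, and base-induced loss of HCl from the β-chloro aldehyde returns the α-seleno enal; no stereocentre is carried forward.

**Step 2**
Reactants: 4 2-phenyl-1,3-dioxan-5-one; 5 (2R,5R)-2,5-dimethylpyrrolidine; 3 2-(phenylselanyl)prop-2-enal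
Product: 8 (1S,3R,5R,6R)-6-hydroxy-3-phenyl-7-(phenylselanyl)-2,4-dioxabicyclo[3.3.1]nonan-9-one (both C7 epimers), via enamine 6 (not isolated), via Michael adduct 7 (not isolated)
Conditions: 4 Å MS, PhMe, 60 °C; then 3, MeCN, −20 °C → rt; then AcOH, NaOAc, H2O, rt
Reagents that add atoms: water, O
Why: Stork enamine α,α′-annulation (Michael addition, then intramolecular enamine aldol, 6-(enolendo)-exo-trig, then iminium hydrolysis), the reaction type that turns cyclohexanone enamines and acrolein into bicyclo[3.3.1]nonan-9-ones; here it forms the C2–C3 and the C5–C6 bond and closes the later cyclohexene as the carbocyclic ring of a 2,4-dioxabicyclo[3.3.1]nonane. The twofold-symmetric amine shields one face of each regioisomeric enamine, so only the enamine towards one of the two enantiotopic α-carbons can be attacked by the acrolein CH2 along the preferred axial trajectory; this choice fixes C2 and is stored in the acetal carbon, so later epimerisation at C2 cannot racemise the material. C6 follows from C2 because the three-carbon bridge can only span two cis-diaxial positions of the dioxane chair, whose equatorial phenyl and axial hydrogen leave room for it. C5 should be set in the aldol step by a closed, acetic-acid-bridged chair transition state that holds the aldehyde oxygen near the enamine nitrogen and so places the new hydroxyl pseudo-axial, anti to the dioxane oxygens (trans to O-6). The step needs attack at the CH2 terminus and a tether that stays saturated: the sp3 C4–SePh carbon prevents the vinylogous 1,5-dicarbonyl anion or pyrylium ion that a propynal-level partner would give, and Bredt's rule blocks dehydration of the bridged ketol.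

**Step 3**
Reactants: 8 (1S,3R,5R,6R)-6-hydroxy-3-phenyl-7-(phenylselanyl)-2,4-dioxabicyclo[3.3.1]nonan-9-one
Product: 10 (1R,3R,5S,8S)-8-hydroxy-3-phenyl-2,4-dioxabicyclo[3.3.1]non-6-en-9-one, via selenoxide 9 (not isolated)
Conditions: NaIO4, NaHCO3, THF/MeOH/H2O, 0 °C → rt
Reagents that add atoms: none
Why: Selenoxide syn-elimination, which for β-hydroxy selenoxides runs away from the carbinol carbon and so gives the C3=C4 olefin and the allylic alcohol; both C4 epimers converge and no other stereocentre is touched.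

**Step 4**
Reactants: 10 (1R,3R,5S,8S)-8-hydroxy-3-phenyl-2,4-dioxabicyclo[3.3.1]non-6-en-9-one
Product: 11 (1R,3R,5S,8S)-8-[(tert-butyldimethylsilyl)oxy]-3-phenyl-2,4-dioxabicyclo[3.3.1]non-6-en-9-one
Conditions: TBSOTf, 2,6-lutidine, CH2Cl2, −78 °C → 0 °C
Reagents that add atoms: tert-butyldimethylsilyl triflate, CC(C)(C)[Si](C)(C)OS(=O)(=O)C(F)(F)F
Why: Silyl ether formation at the hindered axial secondary alcohol; the ketone has only bridgehead α-hydrogens and cannot give a silyl enol ether, and the ether later prevents retro-aldol cleavage and blocks one face of C1.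

**Step 5**
Reactants: 11 (1R,3R,5S,8S)-8-[(tert-butyldimethylsilyl)oxy]-3-phenyl-2,4-dioxabicyclo[3.3.1]non-6-en-9-one
Product: 12 tert-butyldimethyl{[(1S,3R,5S,8S)-9-methylidene-3-phenyl-2,4-dioxabicyclo[3.3.1]non-6-en-8-yl]oxy}silane
Conditions: Ph3PCH3Br, KOtBu, THF, 0 °C → rt
Reagents that add atoms: methyltriphenylphosphonium bromide, C[P+](c1ccccc1)(c1ccccc1)c1ccccc1.[Br-]
Why: Wittig methylenation of a non-enolisable, inductively activated ketone; retro-aldol and β-elimination are excluded because the β-oxygen is silylated and both α-carbons are bridgeheads.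

**Step 6**
Reactants: 12 tert-butyldimethyl{[(1S,3R,5S,8S)-9-methylidene-3-phenyl-2,4-dioxabicyclo[3.3.1]non-6-en-8-yl]oxy}silane
Product: 13 (1R,3R,5S,8S,9S)-8-[(tert-butyldimethylsilyl)oxy]-9-(hydroxymethyl)-3-phenyl-2,4-dioxabicyclo[3.3.1]non-6-en-9-ol
Conditions: OsO4 (cat.), NMO, acetone/H2O, rt
Reagents that add atoms: N-methylmorpholine N-oxide, C[N+]1([O-])CCOCC1; water, O
Why: Upjohn dihydroxylation of the exocyclic olefin from the face turned to the dioxane ring, which has no syn-axial substituent, while the other face is blocked by the axial silyloxy group at C5, so the C1 hydroxyl ends up cis to O-2 and O-6; the ring olefin is screened by the silyl ether on one face and the inward acetal hydrogen on the other.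

**Step 7**
Reactants: 13 (1R,3R,5S,8S,9S)-8-[(tert-butyldimethylsilyl)oxy]-9-(hydroxymethyl)-3-phenyl-2,4-dioxabicyclo[3.3.1]non-6-en-9-ol
Product: 14 [(1R,3R,5S,8S,9S)-8-[(tert-butyldimethylsilyl)oxy]-9-hydroxy-3-phenyl-2,4-dioxabicyclo[3.3.1]non-6-en-9-yl]methyl benzoate
Conditions: BzCl, pyridine, CH2Cl2, −20 °C → 0 °C
Reagents that add atoms: benzoyl chloride, O=C(Cl)c1ccccc1
Why: Selective O-acylation of the primary hydroxyl in the presence of a tertiary one.

**Step 8**
Reactants: 14 [(1R,3R,5S,8S,9S)-8-[(tert-butyldimethylsilyl)oxy]-9-hydroxy-3-phenyl-2,4-dioxabicyclo[3.3.1]non-6-en-9-yl]methyl benzoate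
Product: 15 [(1S,2S,5S,6R)-5-[(tert-butyldimethylsilyl)oxy]-1,2,6-trihydroxycyclohex-3-en-1-yl]methyl benzoate
Conditions: CSA (cat.), MeOH/CH2Cl2, 0 °C → rt
Reagents that add atoms: none
Why: Acid-catalysed transacetalisation; the cis-1,3-diaxially bridging benzylidene acetal is strained and should exchange to benzaldehyde dimethyl acetal under conditions that leave the hindered secondary silyl ether and the benzoate intact.

**Step 9**
Reactants: 15 [(1S,2S,5S,6R)-5-[(tert-butyldimethylsilyl)oxy]-1,2,6-trihydroxycyclohex-3-en-1-yl]methyl benzoate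
Product: 16 [(1R,2R,5S,6R)-5-[(tert-butyldimethylsilyl)oxy]-2-chloro-1,6-dihydroxycyclohex-3-en-1-yl]methyl benzoate
Conditions: PPh3, Cl3CC(O)CCl3, CH2Cl2, −20 °C → 0 °C
Reagents that add atoms: hexachloroacetone, O=C(C(Cl)(Cl)Cl)C(Cl)(Cl)Cl
Why: Appel-type chlorination: the oxyphosphonium ion forms at the less hindered allylic C2 hydroxyl (C6–OH lies between the quaternary and the silyloxy carbon, C1–OH is tertiary) and chloride displaces it by SN2 with inversion, which sets C2 trans to the C1 hydroxyl; the PPh3/hexachloroacetone variant is the one known to convert secondary allylic alcohols without allylic transposition.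

**Step 10**
Reactants: 16 [(1R,2R,5S,6R)-5-[(tert-butyldimethylsilyl)oxy]-2-chloro-1,6-dihydroxycyclohex-3-en-1-yl]methyl benzoate
Product: 17 [(1R,2R,5S,6R)-6-(benzoyloxy)-5-[(tert-butyldimethylsilyl)oxy]-2-chloro-1-hydroxycyclohex-3-en-1-yl]methyl benzoate
Conditions: BzCl, pyridine, DMAP (cat.), CH2Cl2, 0 °C → rt
Reagents that add atoms: benzoyl chloride, O=C(Cl)c1ccccc1
Why: DMAP-catalysed benzoylation of the only secondary hydroxyl; the tertiary hydroxyl does not react and the weak amine base should not close the trans-chlorohydrin to an epoxide.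

**Step 11**
Reactants: 17 [(1R,2R,5S,6R)-6-(benzoyloxy)-5-[(tert-butyldimethylsilyl)oxy]-2-chloro-1-hydroxycyclohex-3-en-1-yl]methyl benzoate
Product: 18 [(1R,2R,5S,6R)-6-(benzoyloxy)-2-chloro-1,5-dihydroxycyclohex-3-en-1-yl]methyl benzoate (target)
Conditions: HF·pyridine, pyridine, THF, 0 °C → rt
Reagents that add atoms: none
Why: Fluoride desilylation under non-basic conditions, which avoids epoxide formation from the chlorohydrin and benzoyl migration from O-6 to O-5.

**Compound list**

1 | acrolein (prop-2-enal) | C=CC=O | starting material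
2 | 3-chloro-2-(phenylselanyl)propanal (racemic) | O=CC(CCl)[Se]c1ccccc1 | intermediate (not isolated)
3 | 2-(phenylselanyl)prop-2-enal | C=C(C=O)[Se]c1ccccc1 | intermediate
4 | 2-phenyl-1,3-dioxan-5-one | O=C1COC(c2ccccc2)OC1 | starting material
5 | (2R,5R)-2,5-dimethylpyrrolidine | C[C@@H]1CC[C@@H](C)N1 | starting material (recovered auxiliary)
6 | (2R,5R)-2,5-dimethyl-1-[(2S)-2-phenyl-4H-1,3-dioxin-5-yl]pyrrolidine (reacting double-bond isomer; equilibrates with the 2R isomer) | C[C@@H]1CC[C@@H](C)N1C1=CO[C@@H](c2ccccc2)OC1 | intermediate (not isolated)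
7 | 3-[(2S,4S)-5-[(2R,5R)-2,5-dimethylpyrrolidin-1-yl]-2-phenyl-4H-1,3-dioxin-4-yl]-2-(phenylselanyl)propanal (both epimers at the selenium-bearing carbon) | C[C@@H]1CC[C@@H](C)N1C1=CO[C@H](c2ccccc2)O[C@H]1CC([Se]c1ccccc1)C=O | intermediate (not isolated)
8 | (1S,3R,5R,6R)-6-hydroxy-3-phenyl-7-(phenylselanyl)-2,4-dioxabicyclo[3.3.1]nonan-9-one (both C7 epimers; phenyl exo, hydroxyl anti to the dioxane bridge) | O=C1[C@@H]2CC([Se]c3ccccc3)[C@H](O)[C@H]1O[C@H](c1ccccc1)O2 | intermediate
9 | (1S,3R,5R,6R)-7-(benzeneseleninyl)-6-hydroxy-3-phenyl-2,4-dioxabicyclo[3.3.1]nonan-9-one | O=C1[C@@H]2CC([Se](=O)c3ccccc3)[C@H](O)[C@H]1O[C@H](c1ccccc1)O2 | intermediate (not isolated)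
10 | (1R,3R,5S,8S)-8-hydroxy-3-phenyl-2,4-dioxabicyclo[3.3.1]non-6-en-9-one | O=C1[C@@H]2C=C[C@H](O)[C@H]1O[C@H](c1ccccc1)O2 | intermediate
11 | (1R,3R,5S,8S)-8-[(tert-butyldimethylsilyl)oxy]-3-phenyl-2,4-dioxabicyclo[3.3.1]non-6-en-9-one | O=C1[C@@H]2C=C[C@H](O[Si](C)(C)C(C)(C)C)[C@H]1O[C@H](c1ccccc1)O2 | intermediate
12 | tert-butyldimethyl{[(1S,3R,5S,8S)-9-methylidene-3-phenyl-2,4-dioxabicyclo[3.3.1]non-6-en-8-yl]oxy}silane | C=C1[C@@H]2C=C[C@H](O[Si](C)(C)C(C)(C)C)[C@H]1O[C@H](c1ccccc1)O2 | intermediate
13 | (1R,3R,5S,8S,9S)-8-[(tert-butyldimethylsilyl)oxy]-9-(hydroxymethyl)-3-phenyl-2,4-dioxabicyclo[3.3.1]non-6-en-9-ol (C9 hydroxyl on the dioxane side) | OC[C@]1(O)[C@@H]2C=C[C@H](O[Si](C)(C)C(C)(C)C)[C@H]1O[C@H](c1ccccc1)O2 | intermediate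
14 | [(1R,3R,5S,8S,9S)-8-[(tert-butyldimethylsilyl)oxy]-9-hydroxy-3-phenyl-2,4-dioxabicyclo[3.3.1]non-6-en-9-yl]methyl benzoate | O=C(OC[C@]1(O)[C@@H]2C=C[C@H](O[Si](C)(C)C(C)(C)C)[C@H]1O[C@H](c1ccccc1)O2)c1ccccc1 | intermediate
15 | [(1S,2S,5S,6R)-5-[(tert-butyldimethylsilyl)oxy]-1,2,6-trihydroxycyclohex-3-en-1-yl]methyl benzoate | O=C(OC[C@]1(O)[C@@H](O)C=C[C@H](O[Si](C)(C)C(C)(C)C)[C@H]1O)c1ccccc1 | intermediate
16 | [(1R,2R,5S,6R)-5-[(tert-butyldimethylsilyl)oxy]-2-chloro-1,6-dihydroxycyclohex-3-en-1-yl]methyl benzoate | O=C(OC[C@]1(O)[C@H](Cl)C=C[C@H](O[Si](C)(C)C(C)(C)C)[C@H]1O)c1ccccc1 | intermediate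
17 | [(1R,2R,5S,6R)-6-(benzoyloxy)-5-[(tert-butyldimethylsilyl)oxy]-2-chloro-1-hydroxycyclohex-3-en-1-yl]methyl benzoate | O=C(OC[C@]1(O)[C@H](Cl)C=C[C@H](O[Si](C)(C)C(C)(C)C)[C@H]1OC(=O)c1ccccc1)c1ccccc1 | intermediate
18 | [(1R,2R,5S,6R)-6-(benzoyloxy)-2-chloro-1,5-dihydroxycyclohex-3-en-1-yl]methyl benzoate | O=C(OC[C@]1(O)[C@H](Cl)C=C[C@H](O)[C@H]1OC(=O)c1ccccc1)c1ccccc1 | target

**Count and risks**

Total steps: 11. Longest linear sequence: 11 steps (1 → 3 → 8 → … → 18); 10 steps counted from ketone 4.

Step 2. What may go wrong: weak discrimination between the two enantiotopic α-carbons in the Michael addition, or retro-aldol/aldol equilibration of the ketol during the buffered hydrolysis, either of which would erode enantiomeric purity or the C5 configuration. Fallback: starting from 4, the annulation would be run in the racemic series with the enamine 1-(2-phenyl-4H-1,3-dioxin-5-yl)pyrrolidine F1 and 3 under the same protocol to give the racemic ketol selenide F2. Oxidation and elimination with NaIO4 would give the racemic allylic alcohol F3. F3 would then be resolved by lipase-catalysed acylation (Candida antarctica lipase B, vinyl acetate, MTBE): by the usual empirical model for secondary alcohols the (8R)-enantiomer should be acylated to the acetate F4, and the unreacted (8S)-alcohol is compound 10, where the route is rejoined.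

Step 6. What may go wrong: poor site or face selectivity in the osmylation, that is, attack on the ring olefin or on the exocyclic olefin from the carbocycle face. Fallback: starting from 12, the acetal would be removed first (CSA, MeOH) to give the bis-allylic diol F5. Its exocyclic olefin would be epoxidised with t-BuOOH and catalytic VO(acac)2, a hydroxyl-directed epoxidation in which both cis allylic hydroxyls deliver the oxidant to the same face of the olefin they flank, to give the spiro-epoxide F6. F6 would be opened at the CH2 terminus with benzoic acid and Ti(OiPr)4 (C-3-selective opening of a 2,3-epoxy alcohol). The product is 15, so steps 7 and 8 are bypassed.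

Step 9. What may go wrong: substitution with allylic transposition (chloride entering at C4), ionisation with loss of configuration, or rear-side participation of the C7 benzoate at C2. Fallback: starting from 15, the cis C1/C2 diol would be converted with trimethyl orthobenzoate and PPTS into the cyclic orthobenzoate F7, which would be opened with TMSCl. The derived 1,3-dioxolan-2-ylium ion should be attacked by chloride at the allylic carbon with inversion, giving the chloride F8 with the benzoate on the tertiary oxygen. Acid-catalysed (CSA) acyl migration to the cis C6 hydroxyl would then give 17, where the route is rejoined and step 10 is bypassed.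

**Further compounds**

F1 | step 2 | 1-(2-phenyl-4H-1,3-dioxin-5-yl)pyrrolidine (racemic) | C1(N2CCCC2)=COC(c2ccccc2)OC1
F2 | step 2 | rac-(1S,3R,5R,6R)-6-hydroxy-3-phenyl-7-(phenylselanyl)-2,4-dioxabicyclo[3.3.1]nonan-9-one (racemate, one enantiomer drawn, both C7 epimers) | O=C1[C@@H]2CC([Se]c3ccccc3)[C@H](O)[C@H]1O[C@H](c1ccccc1)O2
F3 | step 2 | rac-(1R,3R,5S,8S)-8-hydroxy-3-phenyl-2,4-dioxabicyclo[3.3.1]non-6-en-9-one (racemate, one enantiomer drawn) | O=C1[C@@H]2C=C[C@H](O)[C@H]1O[C@H](c1ccccc1)O2
F4 | step 2 | (1S,3S,5R,8R)-9-oxo-3-phenyl-2,4-dioxabicyclo[3.3.1]non-6-en-8-yl acetate | O=C1[C@H]2C=C[C@@H](OC(C)=O)[C@@H]1O[C@@H](c1ccccc1)O2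
F5 | step 6 | (1S,3S,6S)-6-[(tert-butyldimethylsilyl)oxy]-2-methylidenecyclohex-4-ene-1,3-diol | C=C1[C@@H](O)C=C[C@H](O[Si](C)(C)C(C)(C)C)[C@H]1O
F6 | step 6 | (3S,4S,7S,8R)-7-[(tert-butyldimethylsilyl)oxy]-1-oxaspiro[2.5]oct-5-ene-4,8-diol | C1O[C@]12[C@@H](O)C=C[C@H](O[Si](C)(C)C(C)(C)C)[C@H]2O
F7 | step 9 | cyclic orthobenzoate of 15 across O-1 and O-2 (2-methoxy-2-phenyl-1,3-dioxolane fused at C1–C2, C6–OH free, orthoester carbon unassigned) | O=C(OC[C@]12OC(OC)(c3ccccc3)O[C@H]1C=C[C@H](O[Si](C)(C)C(C)(C)C)[C@H]2O)c1ccccc1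
F8 | step 9 | [(1R,2R,5S,6R)-1-(benzoyloxy)-5-[(tert-butyldimethylsilyl)oxy]-2-chloro-6-hydroxycyclohex-3-en-1-yl]methyl benzoate | O=C(OC[C@]1(OC(=O)c2ccccc2)[C@H](Cl)C=C[C@H](O[Si](C)(C)C(C)(C)C)[C@H]1O)c1ccccc1
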